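## The problem

The target is a depside with no stereocentre: two resorcinol-derived benzene rings joined by one aryl ester. Ring A carries the ester carbonyl at C1, a free hydroxyl at C2, a methoxy group at C4 and a heptyl chain at C6. Ring B carries a carboxylic acid at C1, a methoxy group at C2, the ester oxygen at C4 and a pentyl chain at C6. The first difficulty is the ester itself: the ring A carbonyl sits between two ortho substituents, so acylation of a phenol by an activated ring A acid is slow and prone to side reactions. The second is telling four oxygens apart: on ring A the C2 hydroxyl stays free while C4 is methylated, and on ring B C2 is methylated while C4 carries the acyl group. The third is functional-group tolerance: the aryl ester will not survive hydroxide, alkoxide or hydride, so the ring B carboxyl cannot be unmasked by saponification, and the free electron-rich benzoic acid is best revealed last and without heat. Two features make a short solution possible. The ester carbonyl is a single carbon bonded only to ring A C1 and to the ring B C4 oxygen, so it can be delivered as carbon monoxide between an aryl halide and a phenol. A 5-heptylresorcinol diether has a mirror plane, so its two positions flanked by the chain and an oxygen are identical and halogenation there gives one compound.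

## Retrosynthesis

Target 17 to aldehyde 16. The C–O bond of the carboxyl hydroxyl is cut, so the ring B carboxyl is carried through the synthesis as a formyl group. Formylation of olivetol delivers exactly this oxidation state, which saves an oxidation and an esterification compared with carrying an ester. The forward reaction is a chlorite oxidation at about pH 4, which leaves the aryl ester alone. It is asked not to chlorinate the phenolic ring A.

Aldehyde 16 to diol 15 and on to bis-MOM ester 14. The methyl–oxygen bond at ring A C4 and then the two methoxymethyl (MOM) ethers are removed. Keeping the two ring A oxygens identical until the ester exists preserves the symmetry that the iodination relies on. A ring A carrying the C4 methyl from the start would give regioisomeric iodides. Once the ester is in place, the C2 hydroxyl is hydrogen-bonded to the ester carbonyl and the C4 hydroxyl is not, so one equivalent of base and methylating agent should find C4 only. MOM is chosen because dilute acid removes it without touching the aryl ester or the aldehyde.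

Ester 14 to iodide 7, phenol 13 and carbon monoxide. The ring A C1–carbonyl bond and the carbonyl–oxygen bond are cut together. Compared with esterifying a preformed ring A acid, this makes the hindered acyl–oxygen bond on palladium instead of by attack on a shielded carbonyl. It also avoids activated 2-alkoxybenzoyl derivatives altogether. Both fragments are simple trisubstituted or tetrasubstituted benzenes. The forward reaction must favour carbonylative coupling over direct aryl ether formation and over reduction of the C–I bond.

Iodide 7 to arene 6, alkene 5, aldehyde 2, phosphonium salt 3 (through ylide 4) and 3,5-dihydroxybenzaldehyde 1. The C–I bond is cut first, then the chain is cut at its first C–C bond by a Wittig disconnection. Starting from 1 allows the MOM groups to go on before the chain is built, so no demethylation and re-protection are needed. Iodination is asked to go to the carbon next to the chain and not to the carbon between the two ether oxygens.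

Phenol 13 to MOM ether 12, phenol 11, dihydroxyaldehyde 10 (through iminium salt 9) and olivetol 8. The C4 MOM ether and the C2 methyl are removed, then the formyl carbon. Olivetol already holds the pentyl chain and both oxygens, and formylation places the carbon between the chain and one hydroxyl. The chelated hydroxyl next to the aldehyde is the less reactive one, so the C4 hydroxyl is masked first, the C2 hydroxyl is methylated and the mask is removed.

## Roads not taken

Alternative 1: ring B built from acyclic pieces. The cut is through ring B bonds C1–C6 and C2–C3. In the forward direction dibenzyl malonate A1 adds to (E)-non-3-en-2-one A2 in a Michael reaction, and a Dieckmann closure gives racemic benzyl trans-2-hydroxy-4-oxo-6-pentylcyclohex-2-ene-1-carboxylate A3. Dehydrogenation would give benzyl 2,4-dihydroxy-6-pentylbenzoate A4, and protection, methylation and deprotection would give benzyl 4-hydroxy-2-methoxy-6-pentylbenzoate A5.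
- Merits: the materials are cheap, the carboxyl carbon is placed without any regiochemical question, and the carboxyl arrives as a benzyl ester. The synthesis could then end with a hydrogenolysis, which is a gentler last step than an oxidation beside a free phenol.
- Weak points: two stereocentres are made only to be destroyed. The alkoxide base must match the benzyl ester. The aromatisation needs an oxidant that can also halogenate the electron-rich ring. Above all, the plan only makes ring B, which olivetol 8 already supplies intact, and leaves the hindered ester and the ring A oxygen pattern unsolved.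
- Comparison: A5 would need about six steps against four for phenol 13. Alternative 1 is better in its end game. The chosen plan answers with a shorter route whose key step addresses the central problem, and its fallback for the final oxidation joins the same benzyl ester series.

Alternative 2: ring A built on a preformed ester by cycloaddition. The cut is through ring A bonds C1–C2 and C5–C6. 1,3-Dimethoxy-1-(trimethylsilyloxy)buta-1,3-diene A6 would add across the triple bond of benzyl 4-(dec-2-ynoyloxy)-2-methoxy-6-pentylbenzoate A7. Elimination of the methoxy group at the ketene acetal carbon and desilylation would give benzyl 4-[(2-heptyl-6-hydroxy-4-methoxybenzoyl)oxy]-2-methoxy-6-pentylbenzoate A8.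
- Merits: the diene polarity sets the C2 hydroxyl and the C4 methoxy group directly, so ring A needs no protecting group and no late selective methylation. The ester is made while its acyl carbon is still an unhindered alkynoyl carbon. On paper this is the shortest road: after A8 only a hydrogenolysis remains.
- Weak points: an alkynoate with one acceptor group and a heptyl chain on its β carbon is a sluggish dienophile. The heat it would need is hard on a silyl ketene acetal diene. The aryl ester of A7 is also an acylating agent for the nucleophilic diene, and conjugate addition without ring closure is a further leak. The uncertain step comes late and would consume advanced ring B material.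
- Comparison: alternative 2 is ahead by several steps and sets the oxygen pattern without a selective methylation. The chosen plan answers with predictability: oxidative addition, CO insertion and C–O reductive elimination are each established elementary steps, at the price of four simple steps to iodide 7 and two steps to unmask and methylate.

Alternative 3: ester formed by acylketene capture, ring A closed afterwards. The cut is through the ester C–O bond and ring A bond C1–C6. Heating 6-(2,4-dioxoundecyl)-2,2-dimethyl-4H-1,3-dioxin-4-one A9 would release 3,5,7-trioxotetradec-1-en-1-one A10. Phenol A5 would capture it as benzyl 2-methoxy-6-pentyl-4-[(3,5,7-trioxotetradecanoyl)oxy]benzoate A11. Aldol closure of chain C2 onto the C7 ketone and dehydration would give benzyl 4-[(2-heptyl-4,6-dihydroxybenzoyl)oxy]-2-methoxy-6-pentylbenzoate A12.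
- Merits: the ester forms at an unhindered ketene carbon, ring A appears without protecting groups, and neither palladium nor CO is needed.
- Weak points: A9 is a sensitive tricarbonyl compound that needs its own multistep assembly. In A11 the aryl ester is an activated ester: under the base needed for the aldol step, the C5 enol oxygen can attack it and expel the phenoxide of A5 to give a 4-hydroxy-2-pyrone, which destroys the depside bond. A12 would still need the same selective C4 methylation as diol 15, so nothing is saved at the end.
- Comparison: alternative 3 is equal in the late methylation and ahead in protecting-group economy on ring A. The chosen plan answers with stable, easily purified intermediates and with an ester that forms only after ring A is aromatic, so the pyrone pathway cannot operate.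

Key step: step 9

Remark on the chemistry: alkene 5 is carried forward as the mixture of geometric isomers that the Wittig reaction delivers, because step 3 removes the double bond; the target has no stereocentre.

## Route

Step 1
Reactants: 1 3,5-dihydroxybenzaldehyde
Product: 2 3,5-bis(methoxymethoxy)benzaldehyde
Conditions: MOMCl (2.5 equiv), i-Pr2NEt, CH2Cl2/DMF, 0 °C → rt
Reagents that add atoms: chloromethyl methyl ether, COCCl
Why: Williamson-type O-alkylation of both phenols by the reactive α-chloro ether (MOM protection); the aldehyde is untouched and the two ethers keep the ring symmetric.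

Step 2
Reactants: 3 hexyltriphenylphosphonium bromide; 2 3,5-bis(methoxymethoxy)benzaldehyde
Product: 5 1-(hept-1-en-1-yl)-3,5-bis(methoxymethoxy)benzene (E/Z mixture), via hexylidenetriphenylphosphorane 4 (not isolated)
Conditions: KOt-Bu, THF, 0 °C; then 2, 0 °C → rt
Reagents that add atoms: none
Why: Wittig olefination with a non-stabilised ylide joins the six-carbon unit to the formyl carbon; the Z-rich mixture is acceptable because the geometry is erased in step 3, and MOM ethers are stable to the base.

Step 3
Reactants: 5 1-(hept-1-en-1-yl)-3,5-bis(methoxymethoxy)benzene (E/Z mixture)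
Product: 6 1-heptyl-3,5-bis(methoxymethoxy)benzene
Conditions: H2 (1 atm), Pd/C (10 wt %), EtOAc, rt
Reagents that add atoms: none
Why: Catalytic hydrogenation of a styrene-type double bond; aryl MOM ethers are not benzylic C–O bonds and should not be cleaved in a neutral solvent.

Step 4
Reactants: 6 1-heptyl-3,5-bis(methoxymethoxy)benzene
Product: 7 1-heptyl-2-iodo-3,5-bis(methoxymethoxy)benzene
Conditions: NIS (1.05 equiv), MeCN, 0 °C → rt, dark
Reagents that add atoms: N-iodosuccinimide, O=C1CCC(=O)N1I
Why: Electrophilic aromatic iodination; the carbon between the chain and an ether oxygen is para to the other oxygen and less crowded than the carbon between the two oxygens, and the mirror plane of 6 makes both such carbons the same, so one monoiodide should result; no acid is added, so the MOM ethers should survive.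

Step 5
Reactants: 8 olivetol (5-pentylbenzene-1,3-diol)
Product: 10 2,4-dihydroxy-6-pentylbenzaldehyde, via aryliminium chloride 9 (not isolated)
Conditions: POCl3, DMF, 0 °C → rt; then H2O, 50 °C
Reagents that add atoms: N,N-dimethylformamide, CN(C)C=O; water, O
Why: Vilsmeier–Haack formylation; the chloroiminium ion attacks para to one hydroxyl and ortho to the other, next to the chain, as is usual for 5-alkylresorcinols, and water hydrolyses iminium salt 9 to the aldehyde.

Step 6
Reactants: 10 2,4-dihydroxy-6-pentylbenzaldehyde
Product: 11 2-hydroxy-4-(methoxymethoxy)-6-pentylbenzaldehyde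
Conditions: MOMCl (1.05 equiv), i-Pr2NEt, CH2Cl2, 0 °C
Reagents that add atoms: chloromethyl methyl ether, COCCl
Why: Chemoselective MOM protection; the C2 hydroxyl is hydrogen-bonded to the aldehyde and is much less nucleophilic, so one equivalent of reagent should alkylate the C4 hydroxyl only.

Step 7
Reactants: 11 2-hydroxy-4-(methoxymethoxy)-6-pentylbenzaldehyde
Product: 12 2-methoxy-4-(methoxymethoxy)-6-pentylbenzaldehyde
Conditions: MeI, K2CO3, DMF, 40 °C
Reagents that add atoms: iodomethane, CI
Why: Williamson O-methylation; in DMF with excess reagent the chelated phenoxide is alkylated, and the aldehyde has no enolisable hydrogen.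

Step 8
Reactants: 12 2-methoxy-4-(methoxymethoxy)-6-pentylbenzaldehyde
Product: 13 4-hydroxy-2-methoxy-6-pentylbenzaldehyde
Conditions: HCl (3 M aq), THF, 50 °C
Reagents that add atoms: none
Why: Acid-catalysed hydrolysis of the MOM acetal; the methyl ether and the aldehyde are stable to dilute aqueous acid, and the formyl-deactivated ring does not react with the formaldehyde set free.

Step 9
Reactants: 7 1-heptyl-2-iodo-3,5-bis(methoxymethoxy)benzene; 13 4-hydroxy-2-methoxy-6-pentylbenzaldehyde
Product: 14 4-formyl-3-methoxy-5-pentylphenyl 2-heptyl-4,6-bis(methoxymethoxy)benzoate
Conditions: Pd(OAc)2 (5 mol %), Xantphos (7.5 mol %), Et3N (3 equiv), CO (1 atm), toluene, 100 °C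
Reagents that add atoms: carbon monoxide, [C-]#[O+]
Why: Pd(OAc)2 is reduced in the flask to a zerovalent palladium–Xantphos complex, which inserts into the C–I bond of 7; CO then migrates into the aryl–palladium bond to give a divalent aroylpalladium iodide, a step that relieves the crowding between the metal and the two ortho groups. Triethylamine deprotonates 13, whose hydroxyl is acidified by the para formyl group and has no ortho substituent, and the phenoxide replaces iodide on palladium. C–O reductive elimination, favoured by the wide bite angle of Xantphos (4,5-bis(diphenylphosphino)-9,9-dimethylxanthene), releases aryl ester 14 and returns zerovalent palladium. The closest known reaction type is the palladium-catalysed aryloxycarbonylation (Heck carbonylation) of aryl iodides with phenols under 1 atm of CO. No ring is closed and no stereocentre is formed. The selectivity needed is chemoselectivity for the carbonylative ester over the diaryl ether and over reduction of the C–I bond: the two ortho substituents slow direct attack at the aryl–palladium carbon but not CO insertion, and the acyl–oxygen bond is then made at the metal, one atom away from the shielded ring carbon. The MOM ethers leave no second phenol to compete, and the aldehyde of 13 should be inert to acylpalladium species at this temperature.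

Step 10
Reactants: 14 4-formyl-3-methoxy-5-pentylphenyl 2-heptyl-4,6-bis(methoxymethoxy)benzoate
Product: 15 4-formyl-3-methoxy-5-pentylphenyl 2-heptyl-4,6-dihydroxybenzoate
Conditions: HCl (3 M aq), THF, 45 °C
Reagents that add atoms: none
Why: Acid-catalysed hydrolysis of both MOM acetals; the aryl ester of a 2,6-disubstituted benzoic acid resists acid hydrolysis, because addition of water to its shielded carbonyl is slow.

Step 11
Reactants: 15 4-formyl-3-methoxy-5-pentylphenyl 2-heptyl-4,6-dihydroxybenzoate
Product: 16 4-formyl-3-methoxy-5-pentylphenyl 2-heptyl-6-hydroxy-4-methoxybenzoate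
Conditions: MeI (1.1 equiv), K2CO3 (1.1 equiv), acetone, rt
Reagents that add atoms: iodomethane, CI
Why: Chemoselective Williamson methylation; the C4 hydroxyl para to the ester carbonyl is the more acidic and is free, while the C2 hydroxyl is locked in a hydrogen bond to the ester carbonyl, so one equivalent of base and iodomethane should methylate C4 only, as is general for 2,4-dihydroxybenzoates.

Step 12
Reactants: 16 4-formyl-3-methoxy-5-pentylphenyl 2-heptyl-6-hydroxy-4-methoxybenzoate
Product: 17 4-[(2-heptyl-6-hydroxy-4-methoxybenzoyl)oxy]-2-methoxy-6-pentylbenzoic acid
Conditions: NaClO2, NaH2PO4, 2-methylbut-2-ene (excess), t-BuOH/THF/H2O, 0 °C → rt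
Reagents that add atoms: sodium chlorite, [Na+].[O-]Cl=O
Why: Pinnick oxidation; chlorous acid adds to the aldehyde and fragments to the acid at about pH 4, where the aryl ester is stable, and the alkene scavenger removes hypochlorous acid before it can chlorinate ring A.

## Compound list

1 | 3,5-dihydroxybenzaldehyde | O=Cc1cc(O)cc(O)c1 | starting material
2 | 3,5-bis(methoxymethoxy)benzaldehyde | COCOc1cc(C=O)cc(OCOC)c1 | intermediate
3 | hexyltriphenylphosphonium bromide | CCCCCC[P+](c1ccccc1)(c1ccccc1)c1ccccc1.[Br-] | starting material
4 | hexylidenetriphenylphosphorane (not isolated) | CCCCCC=P(c1ccccc1)(c1ccccc1)c1ccccc1 | intermediate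
5 | 1-(hept-1-en-1-yl)-3,5-bis(methoxymethoxy)benzene (E/Z mixture, Z isomer drawn) | CCCCC/C=C\c1cc(OCOC)cc(OCOC)c1 | intermediate
6 | 1-heptyl-3,5-bis(methoxymethoxy)benzene | CCCCCCCc1cc(OCOC)cc(OCOC)c1 | intermediate
7 | 1-heptyl-2-iodo-3,5-bis(methoxymethoxy)benzene | CCCCCCCc1cc(OCOC)cc(OCOC)c1I | intermediate
8 | olivetol (5-pentylbenzene-1,3-diol) | CCCCCc1cc(O)cc(O)c1 | starting material
9 | [(2,4-dihydroxy-6-pentylphenyl)methylidene]dimethylammonium chloride (not isolated) | CCCCCc1cc(O)cc(O)c1C=[N+](C)C.[Cl-] | intermediate
10 | 2,4-dihydroxy-6-pentylbenzaldehyde | CCCCCc1cc(O)cc(O)c1C=O | intermediate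
11 | 2-hydroxy-4-(methoxymethoxy)-6-pentylbenzaldehyde | CCCCCc1cc(OCOC)cc(O)c1C=O | intermediate
12 | 2-methoxy-4-(methoxymethoxy)-6-pentylbenzaldehyde | CCCCCc1cc(OCOC)cc(OC)c1C=O | intermediate
13 | 4-hydroxy-2-methoxy-6-pentylbenzaldehyde | CCCCCc1cc(O)cc(OC)c1C=O | intermediate
14 | 4-formyl-3-methoxy-5-pentylphenyl 2-heptyl-4,6-bis(methoxymethoxy)benzoate | CCCCCCCc1cc(OCOC)cc(OCOC)c1C(=O)Oc1cc(CCCCC)c(C=O)c(OC)c1 | intermediate
15 | 4-formyl-3-methoxy-5-pentylphenyl 2-heptyl-4,6-dihydroxybenzoate | CCCCCCCc1cc(O)cc(O)c1C(=O)Oc1cc(CCCCC)c(C=O)c(OC)c1 | intermediate
16 | 4-formyl-3-methoxy-5-pentylphenyl 2-heptyl-6-hydroxy-4-methoxybenzoate | CCCCCCCc1cc(OC)cc(O)c1C(=O)Oc1cc(CCCCC)c(C=O)c(OC)c1 | intermediate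
17 | 4-[(2-heptyl-6-hydroxy-4-methoxybenzoyl)oxy]-2-methoxy-6-pentylbenzoic acid | CCCCCCCc1cc(OC)cc(O)c1C(=O)Oc1cc(CCCCC)c(C(=O)O)c(OC)c1 | target

## Step count and least certain steps

Total step count: 12. Longest linear sequence: 8 steps (1 to 17 through steps 1–4 and 9–12; the ring B branch from 8 through steps 5–8 and 9–12 is equally long).

Step 9 (key step). The most likely failure is slow capture of the crowded aroylpalladium species by the phenoxide. Reduction of the C–I bond, or hydrolysis of the acyl complex by traces of water, could then overtake ester formation, and the catalyst could be lost as palladium black under the low CO pressure. The fallback sets out from 7 and 13 and comes back at 14, and makes the same two bonds in separate operations. Iodine–magnesium exchange on 7 with i-PrMgCl·LiCl in THF at −20 °C would give [2-heptyl-4,6-bis(methoxymethoxy)phenyl]magnesium chloride F1. Quenching with CO2 and acidic work-up would give 2-heptyl-4,6-bis(methoxymethoxy)benzoic acid F2. Steglich esterification of F2 with 13 (DCC, DMAP, CH2Cl2) would give 14. The acid chloride is avoided on purpose, because 2-(methoxymethoxy)benzoyl chlorides cyclise onto the neighbouring acetal.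

Step 4. Iodination may be sluggish without an acid promoter, while any acid strong enough to activate NIS threatens the MOM ethers. A second iodination, or attack between the two ether oxygens, would also cost material. The fallback sets out from 6 and comes back at 7. Bromination with NBS in MeCN at 0 °C needs no acid and is the best-documented halogenation next to the chain of 5-alkylresorcinol diethers. It would give 2-bromo-1-heptyl-3,5-bis(methoxymethoxy)benzene F3. Bromine–lithium exchange with n-BuLi in THF at −78 °C would give [2-heptyl-4,6-bis(methoxymethoxy)phenyl]lithium F4, stabilised by the ortho acetal oxygen, and quenching with I2 would give 7.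

Step 11. The risks are over-alkylation at the chelated C2 hydroxyl and loss of the depside bond through the ring A phenoxide, since the ring B phenoxide is a fair leaving group. The fallback sets out from 15 and comes back at 16 without any new compound (entered as F0). It is a Mitsunobu etherification with methanol (PPh3, DIAD, MeOH, THF, 0 °C → rt). This activates the alcohol instead of the phenol, runs without carbonate base or a free phenoxide, and is selective for the more acidic, non-chelated hydroxyl.

Step 12. Hypochlorous acid formed during the oxidation may chlorinate ring A if scavenging is incomplete, because ring A then carries a free hydroxyl and a methoxy group. The fallback sets out from 14, where both ring A oxygens are still masked, and comes back at 17.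
- Pinnick oxidation of 14 would give 4-{[2-heptyl-4,6-bis(methoxymethoxy)benzoyl]oxy}-2-methoxy-6-pentylbenzoic acid F5.
- Alkylation of the carboxylate (BnBr, KHCO3, DMF) would give benzyl 4-{[2-heptyl-4,6-bis(methoxymethoxy)benzoyl]oxy}-2-methoxy-6-pentylbenzoate F6.
- Aqueous HCl in THF would give benzyl 4-[(2-heptyl-4,6-dihydroxybenzoyl)oxy]-2-methoxy-6-pentylbenzoate F7.
- MeI and K2CO3 in acetone would give benzyl 4-[(2-heptyl-6-hydroxy-4-methoxybenzoyl)oxy]-2-methoxy-6-pentylbenzoate F8.
- Hydrogenolysis (H2, Pd/C, EtOAc) would give 17.

This costs two extra steps and ends with a hydrogenolysis, which no phenol can interfere with.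

## Further compounds

F1 | step 9 | [2-heptyl-4,6-bis(methoxymethoxy)phenyl]magnesium chloride | CCCCCCCc1cc(OCOC)cc(OCOC)c1[Mg]Cl
F2 | step 9 | 2-heptyl-4,6-bis(methoxymethoxy)benzoic acid | CCCCCCCc1cc(OCOC)cc(OCOC)c1C(=O)O
F3 | step 4 | 2-bromo-1-heptyl-3,5-bis(methoxymethoxy)benzene | CCCCCCCc1cc(OCOC)cc(OCOC)c1Br
F4 | step 4 | [2-heptyl-4,6-bis(methoxymethoxy)phenyl]lithium | CCCCCCCc1cc(OCOC)cc(OCOC)c1[Li]
F0 | step 11 | none | none
F5 | step 12 | 4-{[2-heptyl-4,6-bis(methoxymethoxy)benzoyl]oxy}-2-methoxy-6-pentylbenzoic acid | CCCCCCCc1cc(OCOC)cc(OCOC)c1C(=O)Oc1cc(CCCCC)c(C(=O)O)c(OC)c1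
F6 | step 12 | benzyl 4-{[2-heptyl-4,6-bis(methoxymethoxy)benzoyl]oxy}-2-methoxy-6-pentylbenzoate | CCCCCCCc1cc(OCOC)cc(OCOC)c1C(=O)Oc1cc(CCCCC)c(C(=O)OCc2ccccc2)c(OC)c1
F7 | step 12 | benzyl 4-[(2-heptyl-4,6-dihydroxybenzoyl)oxy]-2-methoxy-6-pentylbenzoate | CCCCCCCc1cc(O)cc(O)c1C(=O)Oc1cc(CCCCC)c(C(=O)OCc2ccccc2)c(OC)c1
F8 | step 12 | benzyl 4-[(2-heptyl-6-hydroxy-4-methoxybenzoyl)oxy]-2-methoxy-6-pentylbenzoate | CCCCCCCc1cc(OC)cc(O)c1C(=O)Oc1cc(CCCCC)c(C(=O)OCc2ccccc2)c(OC)c1
A1 | alternative 1 | dibenzyl malonate | O=C(CC(=O)OCc1ccccc1)OCc1ccccc1
A2 | alternative 1 | (E)-non-3-en-2-one | CCCCC/C=C/C(C)=O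
A3 | alternative 1 | benzyl trans-2-hydroxy-4-oxo-6-pentylcyclohex-2-ene-1-carboxylate (racemic, one enantiomer drawn) | CCCCC[C@@H]1CC(=O)C=C(O)[C@H]1C(=O)OCc1ccccc1
A4 | alternative 1 | benzyl 2,4-dihydroxy-6-pentylbenzoate | CCCCCc1cc(O)cc(O)c1C(=O)OCc1ccccc1
A5 | alternative 1 | benzyl 4-hydroxy-2-methoxy-6-pentylbenzoate | CCCCCc1cc(O)cc(OC)c1C(=O)OCc1ccccc1
A6 | alternative 2 | 1,3-dimethoxy-1-(trimethylsilyloxy)buta-1,3-diene | C=C(OC)C=C(OC)O[Si](C)(C)C
A7 | alternative 2 | benzyl 4-(dec-2-ynoyloxy)-2-methoxy-6-pentylbenzoate | CCCCCCCC#CC(=O)Oc1cc(CCCCC)c(C(=O)OCc2ccccc2)c(OC)c1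
A8 | alternative 2 | benzyl 4-[(2-heptyl-6-hydroxy-4-methoxybenzoyl)oxy]-2-methoxy-6-pentylbenzoate | CCCCCCCc1cc(OC)cc(O)c1C(=O)Oc1cc(CCCCC)c(C(=O)OCc2ccccc2)c(OC)c1
A9 | alternative 3 | 6-(2,4-dioxoundecyl)-2,2-dimethyl-4H-1,3-dioxin-4-one | CCCCCCCC(=O)CC(=O)CC1=CC(=O)OC(C)(C)O1
A10 | alternative 3 | 3,5,7-trioxotetradec-1-en-1-one | CCCCCCCC(=O)CC(=O)CC(=O)C=C=O
A11 | alternative 3 | benzyl 2-methoxy-6-pentyl-4-[(3,5,7-trioxotetradecanoyl)oxy]benzoate | CCCCCCCC(=O)CC(=O)CC(=O)CC(=O)Oc1cc(CCCCC)c(C(=O)OCc2ccccc2)c(OC)c1
A12 | alternative 3 | benzyl 4-[(2-heptyl-4,6-dihydroxybenzoyl)oxy]-2-methoxy-6-pentylbenzoate | CCCCCCCc1cc(O)cc(O)c1C(=O)Oc1cc(CCCCC)c(C(=O)OCc2ccccc2)c(OC)c1
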